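**Retrosynthetic overview**
1. Twelve-membered ring last: C5–C6 bond by intramolecular alkylation of a (Z)-allylic sulfone anion with an (E)-allylic bromide, then reductive desulfonylation and fluoride deprotection.
2. Cyclohexene ring (quaternary C15, C11, C12=C13): Ireland–Claisen ring contraction of a trans-4,6-disubstituted 6-alkenyl δ-lactone.
3. Key C–C bond (C1–C2): intermolecular Michael addition of the lithium enolate of ethyl acetate to an enantiopure 6-alkenyl-5,6-dihydropyran-2-one (sets C1), then α-alkylation with homoprenyl iodide.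
4. Dihydropyranone from a nerol-derived (Z)-enal by Brown allylation (sets C13), acryloylation and ring-closing metathesis; the (Z)-enal comes from nerol through a (Z)-α-iodoenal.
5. Ring order: dihydropyranone (temporary) → cyclohexene → twelve-membered carbocycle.

Assumption: carbon labels C1–C18 are those of the target in bicyclo[9.3.1]pentadecane numbering (C1, C11 bridgeheads; C15 one-carbon bridge; C16 carboxyl carbon; C18 hydroxymethyl carbon), kept for the same carbons in all intermediates; TBS = tert-butyldimethylsilyl, TBDPS = tert-butyldiphenylsilyl, TMSE = 2-(trimethylsilyl)ethyl, Ipc = isopinocampheyl, G = (2Z,6Z)-1-(TBDPS-oxy)-8-(TBS-oxy)-6-methylocta-2,6-dien-2-yl; where a name and a SMILES differ, the SMILES holds.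

**Step 1**
Reactants: 1 nerol [(2Z)-3,7-dimethylocta-2,6-dien-1-ol]
Product: 2 neryl TBS ether [(2Z)-1-(TBS-oxy)-3,7-dimethylocta-2,6-diene]
Conditions: TBSCl, imidazole, CH2Cl2, 0 °C → rt
Reagents that add atoms: tert-butyldimethylsilyl chloride, CC(C)(C)[Si](C)(C)Cl
Why: Routine silylation of a primary allylic alcohol; the Z alkene that becomes C7=C8 is carried through unchanged.

**Step 2**
Reactants: 2 neryl TBS ether
Product: 3 terminal epoxide [tert-butyl{[(2Z)-5-(3,3-dimethyloxiran-2-yl)-3-methylpent-2-enyl]oxy}dimethylsilane; racemic]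
Conditions: mCPBA, NaHCO3, CH2Cl2, −20 → 0 °C
Reagents that add atoms: 3-chloroperoxybenzoic acid, OOC(=O)c1cccc(Cl)c1
Why: Prilezhaev epoxidation goes to the remote, more electron-rich trisubstituted alkene rather than the one deactivated by the allylic silyloxy group; the epoxide stereocentre is destroyed in the next step.

**Step 3**
Reactants: 3 terminal epoxide
Product: 5 (4Z)-6-(TBS-oxy)-4-methylhex-4-enal, via diol 4 (not isolated)
Conditions: H5IO6, THF–Et2O, 0 °C
Reagents that add atoms: none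
Why: Acid-mediated epoxide hydrolysis and Malaprade glycol cleavage in one flask excise acetone and leave the aldehyde carbon that becomes C11, without touching the Z alkene.

**Step 4**
Reactants: 5 (4Z)-6-(TBS-oxy)-4-methylhex-4-enal
Product: 6 (2E,6Z)-8-(TBS-oxy)-6-methylocta-2,6-dienal
Conditions: Ph3P=CHCHO, toluene, 80 °C
Reagents that add atoms: (triphenylphosphoranylidene)acetaldehyde, O=CC=P(c1ccccc1)(c1ccccc1)c1ccccc1
Why: Wittig olefination with a stabilised formyl ylide gives the (E)-enal and adds C12 and C18.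

**Step 5**
Reactants: 6 (2E,6Z)-8-(TBS-oxy)-6-methylocta-2,6-dienal
Product: 7 (2Z,6Z)-2-iodo-8-(TBS-oxy)-6-methylocta-2,6-dienal
Conditions: I2, K2CO3, DMAP (cat.), THF–H2O (1:1), rt
Reagents that add atoms: iodine, I-I
Why: DMAP-mediated α-iodination (conjugate addition, iodination, elimination) gives the thermodynamically preferred (Z)-α-iodoenal with iodine cis to the chain, which fixes the later C13/C10 cis relationship on C12=C11.

**Step 6**
Reactants: 7 (2Z,6Z)-2-iodo-8-(TBS-oxy)-6-methylocta-2,6-dienal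
Product: 8 (2Z,6Z)-2-iodo-8-(TBS-oxy)-6-methylocta-2,6-dien-1-ol
Conditions: NaBH4, CeCl3·7H2O, MeOH, −20 → 0 °C
Reagents that add atoms: none
Why: Luche reduction is 1,2-selective and leaves the vinyl iodide and its geometry intact.

**Step 7**
Reactants: 8 (2Z,6Z)-2-iodo-8-(TBS-oxy)-6-methylocta-2,6-dien-1-ol
Product: 9 vinyl iodide G–I [(2Z,6Z)-1-(TBDPS-oxy)-2-iodo-8-(TBS-oxy)-6-methylocta-2,6-diene]
Conditions: TBDPSCl, imidazole, DMF, rt
Reagents that add atoms: tert-butyldiphenylsilyl chloride, CC(C)(C)[Si](Cl)(c1ccccc1)c1ccccc1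
Why: Silylation of the C18 alcohol with a group that later survives selective removal of the TBS ether.

**Step 8**
Reactants: 9 vinyl iodide G–I
Product: 11 (2Z,6Z)-2-[(TBDPS-oxy)methyl]-8-(TBS-oxy)-6-methylocta-2,6-dienal, via vinyllithium 10 (not isolated)
Conditions: t-BuLi (2.1 equiv), Et2O, −78 °C; DMF, −78 → −40 °C; H2O
Reagents that add atoms: N,N-dimethylformamide, CN(C)C=O
Why: Lithium–iodine exchange proceeds with retention of alkene geometry and Bouveault formylation then gives the (Z)-enal whose formyl carbon C13 is cis to the C10 chain; it is used at once because this isomer is the less stable one.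

**Step 9**
Reactants: 11 (Z)-enal G–CHO
Product: 13 (4R,5Z,9Z)-5-[(TBDPS-oxy)methyl]-11-(TBS-oxy)-9-methylundeca-1,5,9-trien-4-ol, via borinate ester 12 (not isolated)
Conditions: (+)-Ipc2B(allyl), Et2O, −78 °C; then NaOH, H2O2, 0 °C → rt
Reagents that add atoms: (+)-B-allyldiisopinocampheylborane (from (−)-α-pinene), C=CCB([C@H]1C[C@H]2C[C@@H]([C@@H]1C)C2(C)C)[C@H]1C[C@H]2C[C@@H]([C@@H]1C)C2(C)C
Why: Brown asymmetric allylboration (carbonyl allylation) through a chair Zimmerman–Traxler transition state delivers allyl to the Re face and sets C13 as R, fast enough at −78 °C that the (Z)-enal does not isomerise.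

**Step 10**
Reactants: 13 homoallylic alcohol
Product: 14 acrylate of 13 [(4R,5Z,9Z)-5-[(TBDPS-oxy)methyl]-11-(TBS-oxy)-9-methylundeca-1,5,9-trien-4-yl prop-2-enoate]
Conditions: CH2=CHCOCl, Et3N, DMAP (cat.), CH2Cl2, −20 → 0 °C
Reagents that add atoms: acryloyl chloride, C=CC(=O)Cl
Why: Simple O-acylation supplies C15 and C16; C13 is not touched.

**Step 11**
Reactants: 14 acrylate
Product: 15 (6R)-6-G-5,6-dihydro-2H-pyran-2-one
Conditions: second-generation Grubbs catalyst (5 mol %), CH2Cl2 (0.005 M), 40 °C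
Reagents that add atoms: none
Why: Ring-closing metathesis of the two terminal alkenes gives the six-membered unsaturated lactone, while the trisubstituted alkenes are inert under these conditions.

**Step 12**
Reactants: 15 (6R)-6-G-5,6-dihydro-2H-pyran-2-one; 16 ethyl acetate
Product: 19 ethyl 2-[(2R,4R)-2-G-6-oxooxan-4-yl]acetate (side chains trans), via lithium ethyl acetate enolate 17 (not isolated), via lithium lactone enolate 18 (not isolated)
Conditions: 16, LiN(iPr)2, THF, −78 °C; then 15, −78 °C; AcOH quench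
Reagents that add atoms: none
Why: Intermolecular Michael addition of the ester enolate forms C1–C2; axial attack anti to the pseudo-equatorial C6 substituent of the dihydropyranone gives the trans-4,6 lactone and so sets C1 from C13.

**Step 13**
Reactants: 20 5-bromo-2-methylpent-2-ene
Product: 21 5-iodo-2-methylpent-2-ene
Conditions: NaI, acetone, reflux
Reagents that add atoms: sodium iodide, [Na+].[I-]
Why: Finkelstein exchange gives the more reactive homoprenyl iodide for the enolate alkylation.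

**Step 14**
Reactants: 19 trans lactone ester; 21 5-iodo-2-methylpent-2-ene
Product: 23 ethyl 2-[(2R,4R)-2-G-5-(4-methylpent-3-enyl)-6-oxooxan-4-yl]acetate (C5 epimers), via sodium lactone enolate 22 (not isolated)
Conditions: NaN(SiMe3)2 (1.05 equiv), THF, −78 °C, 30 min; then 21, DMPU, −78 → −20 °C
Reagents that add atoms: none
Why: Enolate alkylation; the lactone α-CH2 is four to five pKa units more acidic than the acyclic ester CH2, so the sodium amide gives the lactone enolate 22 (any ester enolate is converted to it by proton transfer), and this sodium enolate is nucleophilic enough for the unactivated primary iodide; the new C15 configuration does not matter because C15 is planarised in the next step.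

**Step 15**
Reactants: 23 α-homoprenyl lactone
Product: 26 (1S,2S,6R)-6-(2-ethoxy-2-oxoethyl)-1-(4-methylpent-3-enyl)-2-[(3Z)-5-(TBS-oxy)-3-methylpent-3-enyl]-3-[(TBDPS-oxy)methyl]cyclohex-3-ene-1-carboxylic acid, via bis(silyl ketene acetal) 24 (not isolated), via trimethylsilyl ester 25 (not isolated)
Conditions: Me3SiCl/Et3N, LiN(iPr)2 (3 equiv), THF, −78 °C → rt; toluene, 110 °C; then MeOH, aq. NaH2PO4
Reagents that add atoms: none
Why: Ireland–Claisen ring contraction of the lactone silyl ketene acetal through the boat transition state forced by the two-carbon tether; C15–C11 forms on the lactone face carrying the alkenyl group (trans to the C1 arm), and the C13/C10-cis alkene places the C10 chain trans to the carboxyl, so C15 and C11 are both set from C13 and C1 (excess base silylates the side-chain ester too, but only the lactone ketene acetal can rearrange).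

**Step 16**
Reactants: 26 cyclohexene acid
Product: 27 TMSE ester of 26 (stereocentres unchanged)
Conditions: Me3SiCH2CH2OH, PPh3, DIAD, THF, 0 °C → rt
Reagents that add atoms: 2-(trimethylsilyl)ethanol, C[Si](C)(C)CCO
Why: Mitsunobu esterification alkylates the carboxylate oxygen, so the hindrance at the quaternary acyl carbon does not matter, and the TMSE group can be removed by fluoride at the end.

**Step 17**
Reactants: 27 TMSE ester
Product: 28 aldehyde (27 with the CH2CO2Et arm on C1 reduced to CH2CHO)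
Conditions: iBu2AlH (1.15 equiv), CH2Cl2, −78 °C; aq. potassium sodium tartrate
Reagents that add atoms: none
Why: Low-temperature partial reduction takes the unhindered ethyl ester to the aldehyde (C3) while the ester on the quaternary carbon is too hindered to react.

**Step 18**
Reactants: 28 aldehyde
Product: 29 (E)-enoate (C1 arm = (2E)-4-ethoxy-3-methyl-4-oxobut-2-enyl)
Conditions: Ph3P=C(Me)CO2Et, toluene, 80 °C
Reagents that add atoms: ethyl 2-(triphenylphosphoranylidene)propanoate, CCOC(=O)C(C)=P(c1ccccc1)(c1ccccc1)c1ccccc1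
Why: Wittig olefination with an α-methyl stabilised ylide gives the (E)-trisubstituted C3=C4 alkene and adds C4, its methyl and C5.

**Step 19**
Reactants: 29 (E)-enoate
Product: 30 allylic alcohol at C6 (29 with OTBS replaced by OH)
Conditions: PPTS, MeOH, rt
Reagents that add atoms: none
Why: Acid-catalysed methanolysis cleaves the primary TBS ether and leaves the more robust TBDPS ether, both esters and the alkenes untouched.

**Step 20**
Reactants: 30 allylic alcohol
Product: 31 (Z)-allylic bromide at C6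
Conditions: CBr4, PPh3, CH2Cl2, −20 → 0 °C
Reagents that add atoms: carbon tetrabromide, BrC(Br)(Br)Br
Why: Appel bromination by SN2 displacement at the primary carbon keeps the Z geometry at low temperature.

**Step 21**
Reactants: 31 allylic bromide
Product: 32 (Z)-allylic phenyl sulfone at C6
Conditions: PhSO2Na, DMF, rt
Reagents that add atoms: sodium benzenesulfinate, [Na+].[O-]S(=O)c1ccccc1
Why: S-alkylation of the sulfinate by SN2 installs the group that will stabilise the C6 carbanion.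

**Step 22**
Reactants: 32 sulfone enoate
Product: 33 allylic alcohol at C5 (C1 arm = (2E)-4-hydroxy-3-methylbut-2-enyl)
Conditions: iBu2AlH (2.5 equiv), CH2Cl2, −78 °C; aq. potassium sodium tartrate
Reagents that add atoms: none
Why: 1,2-Reduction of the conjugated ethyl ester to the (E)-allylic alcohol; the hindered TMSE ester and the sulfone do not react at −78 °C.

**Step 23**
Reactants: 33 hydroxy sulfone
Product: 34 (E)-allylic bromide at C5 (C1 arm = (2E)-4-bromo-3-methylbut-2-enyl)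
Conditions: CBr4, PPh3, CH2Cl2, −20 °C
Reagents that add atoms: carbon tetrabromide, BrC(Br)(Br)Br
Why: Appel bromination gives the primary allylic electrophile for ring closure.

**Step 24**
Reactants: 34 bromo sulfone
Product: 36 TMSE (1S,3E,7Z,11S,15S)-12-[(TBDPS-oxy)methyl]-4,8-dimethyl-15-(4-methylpent-3-enyl)-6-(phenylsulfonyl)bicyclo[9.3.1]pentadeca-3,7,12-triene-15-carboxylate (C6 epimers), via potassium sulfonyl carbanion 35 (not isolated)
Conditions: KN(SiMe3)2, THF (0.002 M, slow addition of 34), −78 → −20 °C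
Reagents that add atoms: none
Why: Intramolecular α-alkylation of the allylic sulfone carbanion (SN2 at the primary allylic bromide) under high dilution closes the twelve-membered ring at C5–C6; α-attack leaves both alkenes in place, and the new C6 centre is removed in the next step.

**Step 25**
Reactants: 36 macrocyclic sulfone
Product: 37 TMSE (1S,3E,7Z,11S,15S)-12-[(TBDPS-oxy)methyl]-4,8-dimethyl-15-(4-methylpent-3-enyl)bicyclo[9.3.1]pentadeca-3,7,12-triene-15-carboxylate
Conditions: PdCl2(dppp) (5 mol %), LiBHEt3, THF, −20 → 0 °C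
Reagents that add atoms: none
Why: Palladium-catalysed reductive desulfonylation through a π-allyl complex delivers hydride to the less hindered secondary terminus C6, which keeps C7=C8 in place and Z; the ester on the quaternary carbon is too hindered to be reduced in this short, cold reaction.

**Step 26**
Reactants: 37 protected macrocycle
Product: 38 target, (1S,3E,7Z,11S,15S)-12-(hydroxymethyl)-4,8-dimethyl-15-(4-methylpent-3-enyl)bicyclo[9.3.1]pentadeca-3,7,12-triene-15-carboxylic acid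
Conditions: Bu4NF, THF, rt → 45 °C; aq. NH4Cl
Reagents that add atoms: none
Why: Fluoride cleaves the TBDPS ether and the TMSE ester (β-elimination to ethene) in one operation, which needs no attack at the hindered acyl carbon and touches no stereocentre.

**Compound list**
1 | nerol, (2Z)-3,7-dimethylocta-2,6-dien-1-ol | CC(C)=CCC/C(C)=C\CO | starting material
2 | neryl TBS ether | CC(C)=CCC/C(C)=C\CO[Si](C)(C)C(C)(C)C | intermediate
3 | terminal epoxide of 2 (racemic) | CC1(C)OC1CC/C(C)=C\CO[Si](C)(C)C(C)(C)C | intermediate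
4 | (6Z)-8-(TBS-oxy)-2,6-dimethyloct-6-ene-2,3-diol (not isolated) | CC(C)(O)C(O)CC/C(C)=C\CO[Si](C)(C)C(C)(C)C | intermediate
5 | (4Z)-6-(TBS-oxy)-4-methylhex-4-enal | O=CCC/C(C)=C\CO[Si](C)(C)C(C)(C)C | intermediate
6 | (2E,6Z)-8-(TBS-oxy)-6-methylocta-2,6-dienal | O=C/C=C/CC/C(C)=C\CO[Si](C)(C)C(C)(C)C | intermediate
7 | (2Z,6Z)-2-iodo-8-(TBS-oxy)-6-methylocta-2,6-dienal | O=C/C(I)=C/CC/C(C)=C\CO[Si](C)(C)C(C)(C)C | intermediate
8 | (2Z,6Z)-2-iodo-8-(TBS-oxy)-6-methylocta-2,6-dien-1-ol | OC/C(I)=C/CC/C(C)=C\CO[Si](C)(C)C(C)(C)C | intermediate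
9 | vinyl iodide G–I, (2Z,6Z)-1-(TBDPS-oxy)-2-iodo-8-(TBS-oxy)-6-methylocta-2,6-diene | CC(C)(C)[Si](OC/C(I)=C/CC/C(C)=C\CO[Si](C)(C)C(C)(C)C)(c1ccccc1)c1ccccc1 | intermediate
10 | vinyllithium G–Li, lithium in place of iodine of 9 with retention (not isolated) | CC(C)(C)[Si](OC/C([Li])=C/CC/C(C)=C\CO[Si](C)(C)C(C)(C)C)(c1ccccc1)c1ccccc1 | intermediate
11 | (2Z,6Z)-2-[(TBDPS-oxy)methyl]-8-(TBS-oxy)-6-methylocta-2,6-dienal | CC(C)(C)[Si](OC/C(C=O)=C/CC/C(C)=C\CO[Si](C)(C)C(C)(C)C)(c1ccccc1)c1ccccc1 | intermediate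
12 | O-(diisopinocampheylboryl) derivative of 13 (not isolated) | C=CC[C@@H](OB([C@H]1C[C@H]2C[C@@H]([C@@H]1C)C2(C)C)[C@H]1C[C@H]2C[C@@H]([C@@H]1C)C2(C)C)/C(CO[Si](c1ccccc1)(c1ccccc1)C(C)(C)C)=C\CC/C(C)=C\CO[Si](C)(C)C(C)(C)C | intermediate
13 | (4R,5Z,9Z)-5-[(TBDPS-oxy)methyl]-11-(TBS-oxy)-9-methylundeca-1,5,9-trien-4-ol | C=CC[C@@H](O)/C(CO[Si](c1ccccc1)(c1ccccc1)C(C)(C)C)=C\CC/C(C)=C\CO[Si](C)(C)C(C)(C)C | intermediate
14 | acrylate of 13 | C=CC[C@@H](OC(=O)C=C)/C(CO[Si](c1ccccc1)(c1ccccc1)C(C)(C)C)=C\CC/C(C)=C\CO[Si](C)(C)C(C)(C)C | intermediate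
15 | (6R)-6-G-5,6-dihydro-2H-pyran-2-one | O=C1C=CC[C@H](/C(CO[Si](c2ccccc2)(c2ccccc2)C(C)(C)C)=C\CC/C(C)=C\CO[Si](C)(C)C(C)(C)C)O1 | intermediate
16 | ethyl acetate | CCOC(C)=O | starting material
17 | lithium enolate of ethyl acetate (not isolated) | [Li]OC(=C)OCC | intermediate
18 | lithium enolate of lactone 19 (not isolated) | [Li]OC1=C[C@@H](CC(=O)OCC)C[C@H](/C(CO[Si](c2ccccc2)(c2ccccc2)C(C)(C)C)=C\CC/C(C)=C\CO[Si](C)(C)C(C)(C)C)O1 | intermediate
19 | ethyl 2-[(2R,4R)-2-G-6-oxooxan-4-yl]acetate (trans) | O=C1C[C@@H](CC(=O)OCC)C[C@H](/C(CO[Si](c2ccccc2)(c2ccccc2)C(C)(C)C)=C\CC/C(C)=C\CO[Si](C)(C)C(C)(C)C)O1 | intermediate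
20 | 5-bromo-2-methylpent-2-ene | CC(C)=CCCBr | starting material
21 | 5-iodo-2-methylpent-2-ene | CC(C)=CCCI | intermediate
22 | sodium enolate of lactone 19 (not isolated) | [Na]OC1=C[C@@H](CC(=O)OCC)C[C@H](/C(CO[Si](c2ccccc2)(c2ccccc2)C(C)(C)C)=C\CC/C(C)=C\CO[Si](C)(C)C(C)(C)C)O1 | intermediate
23 | ethyl 2-[(2R,4R)-2-G-5-(4-methylpent-3-enyl)-6-oxooxan-4-yl]acetate (C5 epimers) | O=C1C(CCC=C(C)C)[C@@H](CC(=O)OCC)C[C@H](/C(CO[Si](c2ccccc2)(c2ccccc2)C(C)(C)C)=C\CC/C(C)=C\CO[Si](C)(C)C(C)(C)C)O1 | intermediate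
24 | bis(trimethylsilyl ketene acetal) of 23, lactone and side-chain ester (not isolated) | C[Si](C)(C)OC1=C(CCC=C(C)C)[C@@H](C=C(OCC)O[Si](C)(C)C)C[C@H](/C(CO[Si](c2ccccc2)(c2ccccc2)C(C)(C)C)=C\CC/C(C)=C\CO[Si](C)(C)C(C)(C)C)O1 | intermediate
25 | trimethylsilyl ester of 26 with the side-chain ester still a silyl ketene acetal (not isolated) | CC(C)=CCC[C@]1(C(=O)O[Si](C)(C)C)[C@@H](C=C(OCC)O[Si](C)(C)C)CC=C(CO[Si](c2ccccc2)(c2ccccc2)C(C)(C)C)[C@@H]1CC/C(C)=C\CO[Si](C)(C)C(C)(C)C | intermediate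
26 | (1S,2S,6R)-6-(2-ethoxy-2-oxoethyl)-1-(4-methylpent-3-enyl)-2-[(3Z)-5-(TBS-oxy)-3-methylpent-3-enyl]-3-[(TBDPS-oxy)methyl]cyclohex-3-ene-1-carboxylic acid | CC(C)=CCC[C@]1(C(=O)O)[C@@H](CC(=O)OCC)CC=C(CO[Si](c2ccccc2)(c2ccccc2)C(C)(C)C)[C@@H]1CC/C(C)=C\CO[Si](C)(C)C(C)(C)C | intermediate
27 | TMSE ester of 26 | CC(C)=CCC[C@]1(C(=O)OCC[Si](C)(C)C)[C@@H](CC(=O)OCC)CC=C(CO[Si](c2ccccc2)(c2ccccc2)C(C)(C)C)[C@@H]1CC/C(C)=C\CO[Si](C)(C)C(C)(C)C | intermediate
28 | aldehyde, 27 with CH2CHO on C1 | CC(C)=CCC[C@]1(C(=O)OCC[Si](C)(C)C)[C@@H](CC=O)CC=C(CO[Si](c2ccccc2)(c2ccccc2)C(C)(C)C)[C@@H]1CC/C(C)=C\CO[Si](C)(C)C(C)(C)C | intermediate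
29 | (E)-enoate, C1 arm (2E)-4-ethoxy-3-methyl-4-oxobut-2-enyl | CC(C)=CCC[C@]1(C(=O)OCC[Si](C)(C)C)[C@@H](C/C=C(\C)C(=O)OCC)CC=C(CO[Si](c2ccccc2)(c2ccccc2)C(C)(C)C)[C@@H]1CC/C(C)=C\CO[Si](C)(C)C(C)(C)C | intermediate
30 | C6 allylic alcohol, C11 arm (3Z)-5-hydroxy-3-methylpent-3-enyl | CC(C)=CCC[C@]1(C(=O)OCC[Si](C)(C)C)[C@@H](C/C=C(\C)C(=O)OCC)CC=C(CO[Si](c2ccccc2)(c2ccccc2)C(C)(C)C)[C@@H]1CC/C(C)=C\CO | intermediate
31 | C6 (Z)-allylic bromide | CC(C)=CCC[C@]1(C(=O)OCC[Si](C)(C)C)[C@@H](C/C=C(\C)C(=O)OCC)CC=C(CO[Si](c2ccccc2)(c2ccccc2)C(C)(C)C)[C@@H]1CC/C(C)=C\CBr | intermediate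
32 | C6 (Z)-allylic phenyl sulfone | CC(C)=CCC[C@]1(C(=O)OCC[Si](C)(C)C)[C@@H](C/C=C(\C)C(=O)OCC)CC=C(CO[Si](c2ccccc2)(c2ccccc2)C(C)(C)C)[C@@H]1CC/C(C)=C\CS(=O)(=O)c2ccccc2 | intermediate
33 | C5 (E)-allylic alcohol of the sulfone | CC(C)=CCC[C@]1(C(=O)OCC[Si](C)(C)C)[C@@H](C/C=C(\C)CO)CC=C(CO[Si](c2ccccc2)(c2ccccc2)C(C)(C)C)[C@@H]1CC/C(C)=C\CS(=O)(=O)c2ccccc2 | intermediate
34 | C5 (E)-allylic bromide of the sulfone | CC(C)=CCC[C@]1(C(=O)OCC[Si](C)(C)C)[C@@H](C/C=C(\C)CBr)CC=C(CO[Si](c2ccccc2)(c2ccccc2)C(C)(C)C)[C@@H]1CC/C(C)=C\CS(=O)(=O)c2ccccc2 | intermediate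
35 | potassium α-sulfonyl carbanion of 34 (not isolated) | CC(C)=CCC[C@]1(C(=O)OCC[Si](C)(C)C)[C@@H](C/C=C(\C)CBr)CC=C(CO[Si](c2ccccc2)(c2ccccc2)C(C)(C)C)[C@@H]1CC/C(C)=C\[CH-]S(=O)(=O)c2ccccc2.[K+] | intermediate
36 | macrocyclic sulfone (C6 epimers), TMSE ester, TBDPS ether | CC(C)=CCC[C@]1(C(=O)OCC[Si](C)(C)C)[C@@H]2CC=C(CO[Si](c3ccccc3)(c3ccccc3)C(C)(C)C)[C@@H]1CC/C(C)=C\C(S(=O)(=O)c1ccccc1)C/C(C)=C/C2 | intermediate
37 | protected macrocycle, TMSE ester and TBDPS ether of the target | CC(C)=CCC[C@]1(C(=O)OCC[Si](C)(C)C)[C@@H]2CC=C(CO[Si](c3ccccc3)(c3ccccc3)C(C)(C)C)[C@@H]1CC/C(C)=C\CC/C(C)=C/C2 | intermediate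
38 | (1S,3E,7Z,11S,15S)-12-(hydroxymethyl)-4,8-dimethyl-15-(4-methylpent-3-enyl)bicyclo[9.3.1]pentadeca-3,7,12-triene-15-carboxylic acid | CC(C)=CCC[C@]1(C(=O)O)[C@@H]2CC=C(CO)[C@@H]1CC/C(C)=C\CC/C(C)=C/C2 | target

**Step count and risks**
Total steps: 26. Longest linear sequence: 25 steps (steps 1–12 and 14–26, from nerol 1); step 13 is the only side branch.

Steps most likely to fail:

Step 15 (Ireland–Claisen ring contraction). The hindered C15–H must be enolised in the presence of the side-chain ester, and the fully substituted ketene acetal must reach a Z-trisubstituted alkene terminus in a boat transition state. The fallback sets out from 15 and comes back at 26. It places the homoprenyl group on the lactone before the Michael addition, so that the conjugate addition itself makes the fully substituted lactone enolate regiospecifically. α-Iodination of 15 (I2, pyridine, CH2Cl2) gives the 3-iodo-dihydropyranone F1. Negishi coupling of F1 with (4-methylpent-3-enyl)zinc iodide F2 (from 21, Zn and LiCl in THF; Pd(PPh3)4) gives the 3-(4-methylpent-3-enyl)dihydropyranone F3. Addition of 17 to F3 at −78 °C, again anti to G, gives the lithium lactone enolate F4, and trapping in the same flask with Me3SiCl gives the single silyl ketene acetal F5. Heating F5 in toluene gives the trimethylsilyl ester F6, and mild aqueous hydrolysis gives 26.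

Step 24 (macrocyclisation). Closing a twelve-membered ring across the trans-1,3 positions of the cyclohexene competes with oligomerisation and with E2 or SN2′ reaction of the allylic bromide. The fallback sets out from 33 and comes back at 36. Acylation of 33 with ClCO2Me and pyridine gives the allylic methyl carbonate F7. The ring is then closed by palladium-catalysed allylic alkylation (Pd(PPh3)4, Ph2PCH2CH2PPh2, THF, 65 °C, slow addition to 0.002 M). Ionisation gives the (E)-configured π-allyl complex and methoxide, which deprotonates the sulfone. Attack of the sulfonyl carbanion at the primary terminus C5 gives 36 without a free strong base or an alkyl halide.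

Step 25 (reductive desulfonylation). Hydride could be delivered to the wrong allyl terminus, the Z geometry of C7=C8 could erode, or LiBHEt3 could attack the ester. The fallback sets out from 36 and comes back at 38. The silicon groups are removed first (Bu4NF, THF) to give the hydroxy acid sulfone F8. The C–S bond of F8 is then cleaved by dissolving-metal reduction (Li, EtNH2, −78 °C, then NH4Cl) on the lithium carboxylate and alkoxide, which no longer contains a reducible ester, giving 38 directly.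

**Further compounds**
F1 | step 15 | (6R)-3-iodo-6-G-5,6-dihydro-2H-pyran-2-one | O=C1C(I)=CC[C@H](/C(CO[Si](c2ccccc2)(c2ccccc2)C(C)(C)C)=C\CC/C(C)=C\CO[Si](C)(C)C(C)(C)C)O1
F2 | step 15 | (4-methylpent-3-enyl)zinc iodide | CC(C)=CCC[Zn]I
F3 | step 15 | (6R)-3-(4-methylpent-3-enyl)-6-G-5,6-dihydro-2H-pyran-2-one | O=C1C(CCC=C(C)C)=CC[C@H](/C(CO[Si](c2ccccc2)(c2ccccc2)C(C)(C)C)=C\CC/C(C)=C\CO[Si](C)(C)C(C)(C)C)O1
F4 | step 15 | lithium enolate of lactone 23 (lactone carbonyl only; not isolated) | [Li]OC1=C(CCC=C(C)C)[C@@H](CC(=O)OCC)C[C@H](/C(CO[Si](c2ccccc2)(c2ccccc2)C(C)(C)C)=C\CC/C(C)=C\CO[Si](C)(C)C(C)(C)C)O1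
F5 | step 15 | trimethylsilyl ketene acetal of lactone 23 (lactone carbonyl only) | C[Si](C)(C)OC1=C(CCC=C(C)C)[C@@H](CC(=O)OCC)C[C@H](/C(CO[Si](c2ccccc2)(c2ccccc2)C(C)(C)C)=C\CC/C(C)=C\CO[Si](C)(C)C(C)(C)C)O1
F6 | step 15 | trimethylsilyl ester of acid 26 | CC(C)=CCC[C@]1(C(=O)O[Si](C)(C)C)[C@@H](CC(=O)OCC)CC=C(CO[Si](c2ccccc2)(c2ccccc2)C(C)(C)C)[C@@H]1CC/C(C)=C\CO[Si](C)(C)C(C)(C)C
F7 | step 24 | allylic methyl carbonate of 33 | CC(C)=CCC[C@]1(C(=O)OCC[Si](C)(C)C)[C@@H](C/C=C(\C)COC(=O)OC)CC=C(CO[Si](c2ccccc2)(c2ccccc2)C(C)(C)C)[C@@H]1CC/C(C)=C\CS(=O)(=O)c2ccccc2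
F8 | step 25 | desilylated macrocyclic sulfone, hydroxy acid (C6 epimers) | CC(C)=CCC[C@]1(C(=O)O)[C@@H]2CC=C(CO)[C@@H]1CC/C(C)=C\C(S(=O)(=O)c1ccccc1)C/C(C)=C/C2
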